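Early on, D lags the loss of Q: in larch at 4.00 min, Q has fallen to 87.3 % of the charge while D stands at 2.1 %. Later D itself falls in cedar, so I reckon its drain in logarithms, as decades per minute.

| flask | Q | E | temperature | remark | time |
|---|---|---|---|---|---|
| larch | 28 mM | 0.20 mM | 75 °C | run made earlier |  |
| cedar | 44 mM | 0.20 mM | 88 °C | run made earlier |  |
| maple | 20 mM | 0.40 mM | 75 °C | run made earlier |  |
| Thursday's | 20 mM | 0.20 mM | 80 °C |  | 80 min |
| Sunday's | 20 mM | 0.20 mM | 95 °C |  | 80 min |

| run | time / min | D / % | Q / % |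
|---|---|---|---|
| larch | 4.00 | 2.1 | 87.3 |
| larch | 12.0 | 13.8 | 64.4 |
| larch | 25.0 | 38.9 | 42.9 |
| larch | 30.0 | 45.3 | 37.3 |
| larch | 50.0 | 68.7 | 17.7 |
| larch | 60.0 | 74.8 | 13.2 |
| larch | 80.0 | 80.7 | 6.1 |
| cedar | 12.0 | 49.8 | 19.6 |
| cedar | 25.0 | 77.5 | 2.7 |
| cedar | 30.0 | 77.2 | 4.3 |
| cedar | 50.0 | 67.2 | 1.4 |
| cedar | 60.0 | 59.2 | 0 |
| cedar | 80.0 | 50.5 | 0.6 |
| maple | 8.00 | 12.2 | 76.3 |
| maple | 20.0 | 39.6 | 50.7 |
| maple | 40.0 | 66.3 | 27.1 |
| maple | 60.0 | 75.9 | 12.9 |
| maple | 80.0 | 82.6 | 5.9 |

(scatter of a reading: 1 percentage point)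



- which of the two there is more of at the end, Thursday's (D / G)
- which of the two there is more of at the end, Sunday's (D / G)
- amount of D at the end, in percent of the Q charged, Thursday's
- amount of D at the end, in percent of the Q charged, Sunday's

In cedar, from 50.0 min to 80.0 min, Q reads 1.4 % or less and D falls from 67.2 % to 50.5 %, a drain of 0.00414 min⁻¹. Maple ends with a gap of 11.5 % of the charge, and its readings put mean D near 55.8 %. Counting the whole gap as G gives at most 0.00112 min⁻¹ at maple's 75 °C.

So the gain, the decades of drain rate won from maple's temperature to cedar's, is at least 0.567. Sunday's step lies 0.538 of that span beyond cedar, so its drain is at least 0.00836 min⁻¹.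

From below: taking mean D in maple as high as its end value gives a steeper gain and 0.0103 min⁻¹, and with all D born at the start, Sunday's keeps 14.9 %. From above: the slower drain, with half of D born by 12.0 min and the rest by 25.0 min, as cedar's readings show, keeps 30.9 %. I commit to the middle in logarithms, 21.5 %, with G ahead on Sunday's. Thursday's drain by the same gain is 0.00185 min⁻¹, so D born at the start keeps 71.1 % and stays ahead.

The forecast puts D ahead on Thursday's, with 79 % of D, and G ahead on Sunday's, with 23 % of D, on the ground that “D then drains to G, first order and E-independent”. Its Sunday figure lies inside my bracket .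

The flasks give 77.6 % of D against 20.6 % of G on Thursday's, and 19.6 % of D against 80.4 % of G on Sunday's, inside the bracket .

    Q → L (k = 9.80 × 10⁻⁴ s⁻¹, Ea = 107 kJ mol⁻¹)
    E + L → E + D (k = 10.0 M⁻¹ s⁻¹, Ea = 45.0 kJ mol⁻¹)
    D → G (k = 7.10 × 10⁻⁵ s⁻¹, Ea = 121 kJ mol⁻¹)
    (constants at 80 °C)

In Thursday's flask the half-life of D by its step to G is 160 min, twice the run's 80 min and much longer than the 12 min half-life of Q by its step to L, and at the end D is made at 0.315 of the rate at which it is used. The gain, at its least value, takes Sunday's D from 48.9 % at 40.0 min to 22.6 % at the end, where the flask holds 19.6 %. It takes Thursday's D from 77.6 % to 3.61 % at 800 min, where that flask holds 3.70 %.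

(The runs were computed from invented constants, and the scatter is random.)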